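The violet and grey flasks hold the same 250 mM of starting material, the limiting reagent, and the same 625 mM of partner, and differ only in free catalyst, 13.0 mM against 26.0 mM.

| flask | starting material | partner | free catalyst | time |
|---|---|---|---|---|
| violet | 250 mM | 625 mM | 13.0 mM |  |
| grey | 250 mM | 625 mM | 26.0 mM |  |
| amber | 250 mM | 1200 mM | 13.0 mM |  |
| red | 380 mM | 625 mM | 13.0 mM |  |
| green | 62.0 mM | 160 mM | 13.0 mM | 36 min |

| run | time / min | [product] / mM |
|---|---|---|
| violet run | 1.4 | 11.0 |
| violet run | 3.2 | 27.5 |
| violet run | 7.2 | 57.4 |
| violet run | 16 | 114.6 |
| violet run | 36 | 189.3 |
| grey run | 1.4 | 25.4 |
| grey run | 3.2 | 56.8 |
| grey run | 7.2 | 113.3 |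
| grey run | 16 | 189.3 |
| grey run | 36 | 239.7 |
| amber run | 1.4 | 10.1 |
| amber run | 3.2 | 26.5 |
| amber run | 7.2 | 58.6 |
| amber run | 16 | 115.8 |
| amber run | 36 | 191.4 |
| red run | 1.4 | 17.2 |
| red run | 3.2 | 38.3 |
| red run | 7.2 | 83.4 |
| red run | 16 | 164.2 |
| red run | 36 | 278.7 |

(scatter of a reading: 0.8 mM)

- Overall: starting material + partner -> product, with free catalyst as catalyst.
- Constant volume, constant temperature.
- Readings of a species count what is bound in complexes too.
- "The second partner" is partner.
- An order is taken over about fifteen percent of the charge, up and down.

1. how the opening rate goes with [free catalyst] round the charge of the violet run: the exponent of the rate at two percent of starting material gone to product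
2. how the opening rate goes with [starting material] round the charge of the violet run: the exponent of the rate at two percent of starting material gone to product (one fixed amount of product, the same in the runs compared)
3. product in the green run at 36 min, as a share of the starting material charged
4. which of these the readings show (an uncatalysed path runs beside / a little impurity takes part of the catalyst at once / the second partner is lost by itself / nothing beyond the main steps / the catalyst dies in pairs)

I compare two times. The violet run reads c(product) = 189.3 mM at 36 min, and the grey run reads 189.3 mM at 16 min. At equal product these two flasks hold equal starting material and equal partner, so if the rate follows the working catalyst, the times stand in the inverse ratio of the working catalyst. That ratio reads 2.25, although the grey charge is twice the violet one. Earlier in the same two runs, the violet run reads 57.4 mM at 7.2 min and the grey run reads 56.8 mM at 3.2 min, nearly equal product at a time ratio of 2.25, so the ratio reads the same early and late. I read this as a fixed loss present from the first reading, not one that grows.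

Subtracting the same amount from both charges until their ratio matches the time ratio gives the catalyst lost at once, 2.60 mM. The violet flask then has 10.4 mM working, and a small fractional change in its charge is a fractional change in the working catalyst larger by the factor charge over working amount, so I expect an order in free catalyst of 1.25.

The amber run, with 1200 mM of partner, reads 191.4 mM at 36 min, close to the violet run. At 7.2 min the red run's product over the violet run's reads 1.45, which is smaller than the charge ratio of 1.52, so I put the order in starting material below one. The green flask has the violet catalyst charge, so I take the violet share at 36 min, 75.7%, as its share, or slightly above.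

The forecast gives 1.25 (1.17 to 1.33), 0.84 (0.74 to 0.95), 76% (68% to 81%) and "a little impurity takes part of the catalyst at once", on the ground: “That fits a fixed loss of catalyst”.

The flask gives 1.2, 0.87, 76.8% and "a little impurity takes part of the catalyst at once".

    free catalyst + starting material → catalyst-substrate complex (4.122 L mol⁻¹ min⁻¹)
    catalyst-substrate complex + partner → loaded catalyst (28.68 L mol⁻¹ min⁻¹)
    loaded catalyst → product + free catalyst (9.480 min⁻¹)
    free catalyst + impurity → spent catalyst

The loss lifts the order in free catalyst: the violet charge gives 1.2, and 0.98 with the impurity taken away. Carried to the green run, the same 2.60 mM leaves 10.4 mM working. Its remaining share of 23.2% at 36 min, raised to the power charge over working catalyst, leaves 83.9% converted. The green flask with the impurity taken away ends at 83.9%.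

(The earlier runs and the new flask come from a simulation on assumed constants; scatter was added.)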